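The readings were computed for substances that don't exist, and the scatter is random.

| flask | solid substrate | coupling partner | protic impurity | remark | time |
|---|---|---|---|---|---|
| ash | 1 M | 0.35 equiv | 0.20 M | run made earlier |  |
| oak | 1 M | 0.52 equiv | 0.20 M | run made earlier |  |
| flask | 1.0 M | 0.700 equiv | 0.200 M |  | 10 h |

- ash (time / h: target / %, solid substrate / %): 2.50: 9, 65; 3.00: 8, 62; 4.00: 10, 48; 6.00: 19, 31; 8.00: 22, 15
- oak (time / h: target / %, solid substrate / %): 2.50: 13, 67; 3.00: 14, 63; 4.00: 17, 51; 6.00: 26, 31; 8.00: 30, 16

(each reading ± 1.5 percentage points)

* when, up to 10 h, the flask holds most target
* the amount of target, in percent of the solid substrate charged, at that time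

- the earlier runs were read with a standard deviation of 1.5 percentage points
- at the start none of the solid substrate is in solution
- a reading or a percentage of target counts all its forms, free or not

**The ratio.** Target at the last reading, 8.00 h, over coupling partner charged is 62.9% in the ash run and 57.7% in the oak run. I assume each target takes one coupling partner, so these are the shares of partner used. Read as a pseudo-first-order loss of partner, they give 5.60 h from ash and 6.45 h from oak for the partner half-life τ, the time in which half of the free partner goes into target. I freeze the oak figure, from the charge nearer this flask's.

**Turned round.** For this flask to peak before 10 h, its target would have to be falling by then. With τ frozen, the flask keeps 34.1% of its partner at 10 h, holds 46.1% target, and still gains 0.0257 h⁻¹ as a fraction of the solid substrate charged. An earlier peak asks for a loss of target faster than that gain. The ash and oak runs each read their highest target at the last reading.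

**The forecast.** It gives 10 h and 46%: “No decline is visible”.

**The flask.** It holds most target at 10.0 h, with 46.4%.

    solid product ⇌ target, rate k1*(cs1 - [target]) while solid is left; crystals form when [target] > cs1 (solubility = 0.110 M, k = 0.340 min⁻¹)
    dissolved substrate + coupling partner → target (k = 0.0230 L mol⁻¹ min⁻¹)
    solid substrate ⇌ dissolved substrate, rate k3*(cs3 - [dissolved substrate]) while solid is left; crystals form when [dissolved substrate] > cs3 (solubility = 0.350 M, k = 0.00540 min⁻¹)
    2 dissolved substrate → side product (k = 0.0390 L mol⁻¹ min⁻¹)
    solid substrate + protic impurity → quenched substrate (k = 0.00670 L mol⁻¹ min⁻¹)

**Partner left.** At that time this flask keeps 34% of its coupling partner, against my 34.1%. In a further flask charged with 0.280 equiv of partner, the same τ leaves the same 34.1% and gives 18.5% target at 10 h. That flask holds 20.9% target, with 25% of its partner left.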